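The runs stem from a simulated flask for an exercise; the scatter is artificial.

A capture share of 0.426 in the spring run and 0.244 in the winter run is what you need from these readings.

| flask | starting complex | incoming ligand | remark | time |
|---|---|---|---|---|
| spring | 0.20 M | 0.050 M | run made earlier |  |
| winter | 0.20 M | 0.20 M | run made earlier |  |
| flask | 0.20 M | 0.100 M |  | 40 min |

- spring (time / min: complex with one exchanged / %): 4.00: 1.7; 6.00: 5.2; 10.0: 6.0; 20.0: 7.8; 30.0: 10.3; 50.0: 11.0
- winter (time / min: complex with one exchanged / %): 8.00: 16.1; 15.0: 17.6; 25.0: 21.6; 30.0: 20.6; 40.0: 24.4; 50.0: 25.7

(standard deviation of a reading: 1 percentage point)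

* equivalents of incoming ligand to starting complex, everything else as given, that leave most complex with one exchanged at 40 min
* the amount of complex with one exchanged then, in percent of the starting complex charged
* the amount of complex with one exchanged with the amounts as given

The capture share is the part of the charged incoming ligand found as complex with one exchanged at the asked time, with spring read between its two neighbouring readings. In your flask, c(incoming ligand) = 0.100 M lies below c(starting complex) = 0.20 M, so incoming ligand is the limiting reagent and its charge is the natural yardstick.

My first pass puts the spring share on your flask and gives 21.3 %, while the winter share gives 12.2 %. One number is therefore not enough: the shares differ by 0.182, more than the 0.0400 that the scatter of one reading puts on a spring share. So go round again. Your charge lies midway between the two runs on a ratio scale, so I estimate the flask's share as their geometric mean, 0.322, and I expect 16.1 %. The readings at two charges show no peak in the amount, so I commit to no optimum.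

The forecast gave 16.5 %, and 30 % at 1.8 equiv, calling the optimum “a judgement”.

The flask gives 16.6 %, a share of 0.332, and its best is 24.1 % at 1.36 equiv.

    complex with one exchanged + incoming ligand ⇌ leaving ligand + complex with two exchanged (K = 6.00, k = 0.680 M⁻¹ min⁻¹)
    starting complex + incoming ligand ⇌ leaving ligand + complex with one exchanged (K = 21.0, k = 0.350 M⁻¹ min⁻¹)
    complex with one exchanged ⇌ isomer of the product (K = 0.840, k = 1.30 min⁻¹)

Now take the neighbour with 0.40 M of incoming ligand, twice the winter charge. Going from your flask to winter, also twice the ligand, multiplied my estimated share by 0.758. The same step gives 0.185, hence 37.0 %. That neighbour gives 21.8 %, a share of 0.109, while complex with two exchanged stands at 50.7 %.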